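If two flasks sit at one temperature with one catalyst charge, they should run on one clock, whatever else the recipe holds. Gamma and Monday's are such a pair, so here is my own reckoning for Monday's.

the same everywhere: free catalyst 51 µM
- alpha: starting material 0.051 M; partner 0.051 M; second substrate 0.051 M; protic impurity 5.1 mM; temperature 35 °C; run made earlier
- gamma: starting material 0.071 M; partner 0.051 M; second substrate 0.051 M; protic impurity 5.1 mM; temperature 50 °C; run made earlier
- epsilon: starting material 0.11 M; partner 0.051 M; second substrate 0.051 M; protic impurity 5.1 mM; temperature 35 °C; run made earlier
- Sunday's: starting material 0.051 M; partner 0.0510 M (fed, over 3.0 min); second substrate 0.0510 M; protic impurity 5.10 mM; temperature 50 °C; all else is in the flask from the start; the feed brings no volume worth counting; time 8.0 min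
- Thursday's: starting material 0.051 M; partner 0.0510 M; second substrate 0.0510 M; protic impurity 5.10 mM; everything together at the start at 10 °C, warmed to 50 °C at 3.0 min; time 8.0 min
- Monday's: starting material 0.051 M; partner 0.0510 M; second substrate 0.0510 M; protic impurity 5.10 mM; temperature 50 °C; everything together at the start; time 8.0 min
- Tuesday's: starting material 0.051 M (fed, over 3.0 min); partner 0.0510 M; second substrate 0.0510 M; protic impurity 5.10 mM; the addition at 10 °C, then warmed to 50 °C; the feed brings no volume worth counting; time 8.0 min

| run | time / min | target / % |
|---|---|---|
| alpha | 1.33 | 24.7 |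
| alpha | 3.00 | 40.9 |
| alpha | 4.00 | 46.1 |
| alpha | 6.00 | 54.4 |
| alpha | 8.00 | 60.2 |
| alpha | 10.0 | 62.7 |
| gamma | 0.250 | 10.5 |
| gamma | 0.667 | 20.7 |
| gamma | 1.33 | 31.9 |
| gamma | 2.00 | 39.4 |
| gamma | 3.00 | 44.3 |
| gamma | 4.00 | 47.4 |
| gamma | 5.00 | 50.8 |
| epsilon | 0.500 | 10.1 |
| epsilon | 1.33 | 21.6 |
| epsilon | 3.00 | 31.0 |
| epsilon | 4.00 | 36.2 |
| epsilon | 6.00 | 39.2 |
| epsilon | 8.00 | 40.1 |
| epsilon | 10.0 | 40.1 |

(readings scatter by 0.5 percentage points)

1. the flask that comes out highest in amount of target, in percent of the starting material charged, or "all alike" when all lie within 1.5 percentage points (Sunday's / Thursday's / Monday's / Tuesday's / all alike)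
2. target at the end, in percent of the starting material charged, Sunday's
3. target at the end, in percent of the starting material charged, Thursday's
4. target at the end, in percent of the starting material charged, Monday's
5. target at the end, in percent of the starting material charged, Tuesday's



Start from above. In epsilon, partner is the limiting reagent (0.051 M against 0.11 M), and target levels at 40.1%. That is 0.0441 M, or 86.5% of Monday's charge. This ceiling is loose.

Now suppose the target rate goes as [starting material][partner] times catalyst. Divide the rate by that product and the recipe drops out. Gamma's last reading, at 5.00 min, then gives a sum: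

ln( [partner at start][starting material now] / ([starting material at start][partner now]) ) / (difference of the charges) = 26.0 /M

Call this the exposure: the rate over that product, added up over time. I neglect the side paths of partner on both sides.

With equal charges, exposure is the reciprocal of [starting material] now minus its reciprocal at the start. Exposure only adds up, so on this reckoning Monday's has at least gamma's 26.0 /M by 8.0 min:

lower bound = 57.0%

Gamma's exposure at 3.00 min is 18.7 /M, so it was growing by 3.63 /M/min. Nothing feeds the catalyst, so that pace should not rise. Holding it up to 8.0 min gives an exposure of 36.8 /M, and so: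

upper bound = 65.3%

The forecast reads: “Target rises about exponentially, first order in starting material”. It puts Monday's at 53% (49% to 57%), below the bracket. It gives Sunday's 35%, Tuesday's 54% and Thursday's 55%, and names Thursday's highest.

Monday's comes out highest, at 62.5%, inside the bracket, with Thursday's at 60.3%, Tuesday's at 58.5% and Sunday's at 54.4%.

    second substrate + partner + free catalyst → free catalyst + second product (k = 122 /M²/s, Ea = 38.0 kJ/mol)
    partner + protic impurity → quenched reagent (k = 0.441 /M/s, Ea = 54.0 kJ/mol)
    free catalyst → spent catalyst (k = 0.00282 /s, Ea = 83.0 kJ/mol)
    starting material + partner + free catalyst → free catalyst + target (k = 3080 /M²/s, Ea = 35.0 kJ/mol)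
    (constants at 50 °C)

Free catalyst in Monday's stands at 25.8% at 8.00 min, the same as in Sunday's (25.8%). Read back, Monday's result is an exposure of 32.7 /M, above gamma's 26.0 /M and below the 36.8 /M cap.

The equal-charge line does not hold in a fed flask: Sunday's partner averages 0.0172 M over the first 3.0 min, against 0.0297 M in Monday's. For a fed flask the line therefore gives a ceiling. Sunday's neighbour is fed too and holds 8.7 × 10⁻⁵ M of free catalyst. Scaled by the catalyst charge, Monday's exposure becomes 55.7 /M, which gives a ceiling of 74.0%. The neighbour comes out at 65.2%, below it.

The earlier runs and the new flask stem from a simulated flask on assumed constants; scatter was added.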